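The quinone ring is assembled last from three pieces. With the ring numbered C1 (carbonyl between the substituents), C2 (methyl-bearing), C3, C4 (second carbonyl), C5, C6 (chain-bearing), a Dötz [3+2+1] benzannulation unites the terminal alkyne of the complete side chain (C5, C6), the propenyl(methoxy)carbene ligand of a chromium complex (C4, C3, C2 plus methyl) and one CO ligand (C1), forming C4–C5, C6–C1 and C1–C2 at once; cerium oxidation then gives the quinone. The step exploits the 2,6-pattern: a terminal alkyne places its substituent beside the CO-derived carbon. The precursor is an acyclic enyne diketone on the cis-1,2-dimethylcyclopentane, made by asymmetric allylation and cuprate addition to a bicyclooctenone.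

Key step: step 14

Remark on the chemistry: the sense of induction in step 2 is assumed to be that of the six-membered-ring series ((R)-ligand gives (R)-ketone 4); if it proves opposite, the antipodal ligand is used, and enantiomeric purity can be raised by crystallising a derivative of 4 if needed.

Step 1
Reactants: 1 diallyl adipate
Product: 3 allyl 1-methyl-2-oxocyclopentane-1-carboxylate (racemic), via sodium enolate of allyl 2-oxocyclopentane-1-carboxylate 2 (not isolated)
Conditions: NaH (1.05 equiv), THF, 40 °C; then MeI (1.5 equiv), 0 °C to rt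
Reagents that add atoms: iodomethane, CI
Why: Dieckmann condensation gives the stabilised β-keto ester enolate, which is C-methylated in the same flask (enolate alkylation); the quaternary centre is racemic on purpose because step 2 passes through an achiral enolate.

Step 2
Reactants: 3 allyl 1-methyl-2-oxocyclopentane-1-carboxylate
Product: 4 (R)-2-allyl-2-methylcyclopentan-1-one
Conditions: Pd2(dba)3 (2.5 mol %), (R)-t-BuPHOX [(R)-4-tert-butyl-2-(2-diphenylphosphinophenyl)-4,5-dihydrooxazole] (6 mol %), toluene, 25 °C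
Reagents that add atoms: none
Why: Decarboxylative asymmetric allylic alkylation (Tsuji allylation with a chiral phosphinooxazoline): zerovalent palladium ionises the allyl ester, CO2 is lost and the chiral allylpalladium enolate recombines on one enolate face, which should set the quaternary centre as R.

Step 3
Reactants: 4 (R)-2-allyl-2-methylcyclopentan-1-one
Product: 5 (R)-2-methyl-2-(2-oxopropyl)cyclopentan-1-one
Conditions: PdCl2 (10 mol %), CuCl (1 equiv), O2 (balloon), DMF/H2O 7:1, rt
Reagents that add atoms: water, O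
Why: Tsuji–Wacker oxidation: Markovnikov hydroxypalladation of the monosubstituted alkene and β-hydride elimination give the methyl ketone, and the quaternary centre cannot epimerise.

Step 4
Reactants: 5 (R)-2-methyl-2-(2-oxopropyl)cyclopentan-1-one
Product: 6 (R)-6a-methyl-4,5,6,6a-tetrahydropentalen-2(1H)-one
Conditions: KOH (powdered), xylenes, 110 °C, Dean–Stark
Reagents that add atoms: none
Why: Intramolecular aldol condensation: only attack of the methyl-ketone enolate on the ring carbonyl gives a β-hydroxy ketone that can dehydrate (the bridged alternative is reversible and cannot eliminate), and removal of water drives formation of the bicyclo[3.3.0]oct-1-en-3-one.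

Step 5
Reactants: 6 (R)-6a-methyl-4,5,6,6a-tetrahydropentalen-2(1H)-one
Product: 7 trimethyl{[(3aS,6aR)-3a,6a-dimethyl-1,3a,4,5,6,6a-hexahydropentalen-2-yl]oxy}silane
Conditions: Me2CuLi (2 equiv, from MeLi and CuI), TMSCl (4 equiv), THF/Et2O, −78 to −20 °C; Et3N, pentane work-up
Reagents that add atoms: lithium dimethylcuprate, [Li+].C[Cu-]C (made from methyllithium, [Li]C, and CuI); chlorotrimethylsilane, C[Si](C)(C)Cl
Why: TMSCl-accelerated conjugate addition of a lithium dialkylcuprate: methyl can only enter cis to the angular methyl because the diquinane must stay cis-fused, which sets the second quaternary centre, and silylation of the enolate as formed fixes the double bond on the side of the new centre (the free ketone would be meso, so the enolate must not be protonated).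

Step 6
Reactants: 7 trimethyl{[(3aS,6aR)-3a,6a-dimethyl-1,3a,4,5,6,6a-hexahydropentalen-2-yl]oxy}silane
Product: 8 2-[(1R,2R)-2-formyl-1,2-dimethylcyclopentyl]acetic acid
Conditions: O3, CH2Cl2/MeOH, −78 °C; then Me2S, −78 °C to rt; aqueous work-up
Reagents that add atoms: ozone, [O-][O+]=O
Why: Ozonolysis of a silyl enol ether: cleavage of the enol double bond gives the aldehyde on the new quaternary carbon and, after loss of silicon, the acetic acid arm on the other; neither centre has an α-hydrogen.

Step 7
Reactants: 8 2-[(1R,2R)-2-formyl-1,2-dimethylcyclopentyl]acetic acid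
Product: 10 (4aR,7aR)-4a,7a-dimethyl-1-(3-methylbut-2-en-1-yl)hexahydrocyclopenta[c]pyran-3(1H)-one (C-1 epimers), via hydroxy acid 9 (not isolated)
Conditions: prenyl chloride (3 equiv), activated Ba (from BaI2 and 2 lithium biphenylide), THF, −78 °C; add 8, −78 °C; then 1 M HCl, rt
Reagents that add atoms: prenyl chloride (1-chloro-3-methylbut-2-ene), CC(C)=CCCl, used as prenylbarium chloride, CC(C)=CC[Ba]Cl
Why: α-Selective allylbarium addition to an aldehyde: after one equivalent is consumed by the acid proton, prenylbarium chloride attacks through its unsubstituted CH2 terminus to give the linear prenyl carbinol 9, which closes to the cis-fused δ-lactone on acidification; the carbinol centre forms unselectively and is erased in step 11.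

Step 8
Reactants: 11 isoprene, 12 benzenesulfonyl chloride
Product: 13 {[(2E)-4-chloro-2-methylbut-2-en-1-yl]sulfonyl}benzene
Conditions: CuCl (5 mol %), Et3N·HCl (5 mol %), MeCN, 90 °C (sealed); crystallisation of the E isomer
Reagents that add atoms: none
Why: Copper-catalysed atom-transfer (Kharasch-type) chlorosulfonylation of a 1,3-diene: the sulfonyl radical adds to the CH2 next to the methyl-bearing carbon to give the tertiary allylic radical, chlorine is delivered to the far terminus (1,4-addition), and the preferred E-alkene should be obtained pure by crystallisation.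

Step 9
Reactants: 13 {[(2E)-4-chloro-2-methylbut-2-en-1-yl]sulfonyl}benzene, 14 ethynyltrimethylsilane
Product: 15 trimethyl[(4E)-5-methyl-6-(phenylsulfonyl)hex-4-en-1-yn-1-yl]silane
Conditions: CuI (10 mol %), n-Bu4NI (10 mol %), K2CO3 (1.5 equiv), DMF, rt
Reagents that add atoms: none
Why: Copper-catalysed coupling of a terminal alkyne with a primary allylic halide: the copper acetylide displaces chloride at the unhindered CH2 (SN2, not SN2′ at the trisubstituted carbon), giving the skipped enyne with the E-alkene intact, and carbonate is too weak a base to touch the sulfone.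

Step 10
Reactants: 10 (4aR,7aR)-4a,7a-dimethyl-1-(3-methylbut-2-en-1-yl)hexahydrocyclopenta[c]pyran-3(1H)-one, 15 trimethyl[(4E)-5-methyl-6-(phenylsulfonyl)hex-4-en-1-yn-1-yl]silane
Product: 17 (4E)-1-[(1R,2R)-2-(1-hydroxy-4-methylpent-3-en-1-yl)-1,2-dimethylcyclopentyl]-4-methyl-3-(phenylsulfonyl)oct-4-en-7-yn-2-one (diastereomer mixture), via silylated keto sulfone 16 (not isolated)
Conditions: 15 (2.3 equiv), n-BuLi (2.2 equiv), THF, −78 °C; add 10, −78 to −20 °C; then MeOH, K2CO3 (0.2 equiv), 0 °C to rt; aq. NH4Cl
Reagents that add atoms: none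
Why: Acylation of an α-sulfonyl carbanion by a lactone: the lithiated allylic sulfone attacks the lactone carbonyl only through its sulfonyl-bearing carbon (alkene position and E-geometry retained), the β-keto sulfone is deprotonated by the second equivalent so that no second addition occurs, and methoxide formed on adding methanol cleaves the C(sp)–Si bond while the keto sulfone is protected as its enolate; diastereomers and hemiketal forms converge later.

Step 11
Reactants: 17 (4E)-1-[(1R,2R)-2-(1-hydroxy-4-methylpent-3-en-1-yl)-1,2-dimethylcyclopentyl]-4-methyl-3-(phenylsulfonyl)oct-4-en-7-yn-2-one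
Product: 18 (4E)-1-[(1R,2R)-1,2-dimethyl-2-(4-methylpent-3-enoyl)cyclopentyl]-4-methyl-3-(phenylsulfonyl)oct-4-en-7-yn-2-one
Conditions: Dess–Martin periodinane (1.5 equiv), CH2Cl2, 0 °C to rt
Reagents that add atoms: none
Why: Dess–Martin oxidation of the hindered secondary alcohol, drawn from the hemiketal equilibrium through the open hydroxy ketone, removes the stray carbinol centre without touching alkyne, alkenes or sulfone.

Step 12
Reactants: 18 (4E)-1-[(1R,2R)-1,2-dimethyl-2-(4-methylpent-3-enoyl)cyclopentyl]-4-methyl-3-(phenylsulfonyl)oct-4-en-7-yn-2-one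
Product: 19 (4E)-1-[(1R,2R)-1,2-dimethyl-2-(4-methylpent-3-enoyl)cyclopentyl]-4-methyloct-4-en-7-yn-2-one
Conditions: SmI2 (3 equiv), THF/MeOH, −78 °C, 10 min; aq. NH4Cl at −78 °C
Reagents that add atoms: none
Why: Reductive desulfonylation of a β-keto sulfone by single-electron transfer from SmI2: the samarium dienolate is protonated by methanol at the α-carbon at −78 °C, which should leave the β,γ-unsaturated ketone and the E-alkene in place, while the hindered isolated ketone and the alkyne are not reduced under these conditions.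

Step 13
Reactants: 20 (E)-1-bromoprop-1-ene, 21 hexacarbonylchromium Cr(CO)6
Product: 24 pentacarbonyl[(2E)-1-methoxybut-2-en-1-ylidene]chromium, via (E)-prop-1-enyllithium 22 (not isolated), via lithium acylchromate 23 (not isolated)
Conditions: t-BuLi (2 equiv), Et2O, −78 °C; Cr(CO)6, 0 °C to rt; then Me3OBF4, CH2Cl2, 0 °C
Reagents that add atoms: trimethyloxonium tetrafluoroborate, C[O+](C)C.F[B-](F)(F)F
Why: Fischer carbene synthesis: bromine–lithium exchange with retention gives the E-alkenyllithium, which adds to a CO ligand of Cr(CO)6, and the acylchromate is O-methylated by the oxonium salt.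

Step 14
Reactants: 19 (4E)-1-[(1R,2R)-1,2-dimethyl-2-(4-methylpent-3-enoyl)cyclopentyl]-4-methyloct-4-en-7-yn-2-one, 24 pentacarbonyl[(2E)-1-methoxybut-2-en-1-ylidene]chromium
Product: 26 2-{(2E)-6-[(1R,2R)-1,2-dimethyl-2-(4-methylpent-3-enoyl)cyclopentyl]-3-methyl-5-oxohex-2-en-1-yl}-6-methylcyclohexa-2,5-diene-1,4-dione (target), via 4-methoxyphenol 25 (not isolated)
Conditions: 24 (1.5 equiv), THF (0.05 M, degassed), 50 °C; then (NH4)2Ce(NO3)6 (6 equiv), MeCN/H2O, 0 °C
Reagents that add atoms: water, O
Why: Dötz benzannulation ([3+2+1]): loss of one CO from 24 lets the terminal alkyne of 19 insert into the chromium–carbene bond with its unsubstituted carbon bonded to the former carbene carbon (C4–C5), CO insertion gives a chromium-bound dienylketene (C6–C1), and 6π-electrocyclisation with tautomerisation closes the ring (C1–C2) to the 4-methoxyphenol 25 held on Cr(CO)3. The closest known reaction type is the benzannulation of alkenyl(alkoxy)carbene chromium complexes with terminal alkynes followed by oxidative work-up to p-quinones. The six-membered carbocycle is closed by a thermal 6π-electrocyclisation of the metal-templated dienylketene after two intermolecular insertions. No stereocentre is formed; the two quaternary centres are remote and non-epimerisable and neither alkene takes part. The step needs regioselective insertion, secured by the steric difference between H and the CH2 chain on the alkyne (chain beside the CO-derived C1, hence the 2,6- and not the 2,5-pattern), and chemoselectivity over two ketones and two trisubstituted alkenes, secured by neutral conditions at 50 °C under which alkenylcarbene chromium complexes neither cyclopropanate unactivated alkenes nor add to ketones and in THF give phenol rather than five-membered-ring products. (NH4)2Ce(NO3)6 then strips chromium and oxidises the 4-methoxyphenol to the quinone with loss of methanol, the C4 oxygen coming from water.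

Compound list
1 | diallyl adipate | C=CCOC(=O)CCCCC(=O)OCC=C | starting material
2 | sodium enolate of allyl 2-oxocyclopentane-1-carboxylate | [Na+].[O-]C1=C(CCC1)C(=O)OCC=C | intermediate
3 | allyl 1-methyl-2-oxocyclopentane-1-carboxylate (racemic) | C=CCOC(=O)C1(C)CCCC1=O | intermediate
4 | (R)-2-allyl-2-methylcyclopentan-1-one | C[C@]1(CC=C)CCCC1=O | intermediate
5 | (R)-2-methyl-2-(2-oxopropyl)cyclopentan-1-one | CC(=O)C[C@@]1(C)CCCC1=O | intermediate
6 | (R)-6a-methyl-4,5,6,6a-tetrahydropentalen-2(1H)-one | O=C1C=C2CCC[C@]2(C)C1 | intermediate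
7 | trimethyl{[(3aS,6aR)-3a,6a-dimethyl-1,3a,4,5,6,6a-hexahydropentalen-2-yl]oxy}silane (cis-fused) | C[Si](C)(C)OC1=C[C@]2(C)CCC[C@]2(C)C1 | intermediate
8 | 2-[(1R,2R)-2-formyl-1,2-dimethylcyclopentyl]acetic acid | O=C[C@]1(C)CCC[C@]1(C)CC(=O)O | intermediate
9 | 2-[(1R,2R)-2-(1-hydroxy-4-methylpent-3-en-1-yl)-1,2-dimethylcyclopentyl]acetic acid (carbinol epimers) | CC(C)=CCC(O)[C@]1(C)CCC[C@]1(C)CC(=O)O | intermediate
10 | (4aR,7aR)-4a,7a-dimethyl-1-(3-methylbut-2-en-1-yl)hexahydrocyclopenta[c]pyran-3(1H)-one (cis-fused δ-lactone, C-1 epimers) | CC(C)=CCC1OC(=O)C[C@@]2(C)CCC[C@@]12C | intermediate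
11 | isoprene | C=CC(C)=C | starting material
12 | benzenesulfonyl chloride | O=S(=O)(Cl)c1ccccc1 | starting material
13 | {[(2E)-4-chloro-2-methylbut-2-en-1-yl]sulfonyl}benzene | O=S(=O)(C/C(C)=C/CCl)c1ccccc1 | intermediate
14 | ethynyltrimethylsilane | C#C[Si](C)(C)C | starting material
15 | trimethyl[(4E)-5-methyl-6-(phenylsulfonyl)hex-4-en-1-yn-1-yl]silane | O=S(=O)(C/C(C)=C/CC#C[Si](C)(C)C)c1ccccc1 | intermediate
16 | (4E)-1-[(1R,2R)-2-(1-hydroxy-4-methylpent-3-en-1-yl)-1,2-dimethylcyclopentyl]-4-methyl-3-(phenylsulfonyl)-8-(trimethylsilyl)oct-4-en-7-yn-2-one (diastereomer mixture) | CC(C)=CCC(O)[C@]1(C)CCC[C@]1(C)CC(=O)C(S(=O)(=O)c1ccccc1)/C(C)=C/CC#C[Si](C)(C)C | intermediate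
17 | (4E)-1-[(1R,2R)-2-(1-hydroxy-4-methylpent-3-en-1-yl)-1,2-dimethylcyclopentyl]-4-methyl-3-(phenylsulfonyl)oct-4-en-7-yn-2-one (diastereomer mixture, open form drawn) | CC(C)=CCC(O)[C@]1(C)CCC[C@]1(C)CC(=O)C(S(=O)(=O)c1ccccc1)/C(C)=C/CC#C | intermediate
18 | (4E)-1-[(1R,2R)-1,2-dimethyl-2-(4-methylpent-3-enoyl)cyclopentyl]-4-methyl-3-(phenylsulfonyl)oct-4-en-7-yn-2-one (C-3 epimers) | CC(C)=CCC(=O)[C@]1(C)CCC[C@]1(C)CC(=O)C(S(=O)(=O)c1ccccc1)/C(C)=C/CC#C | intermediate
19 | (4E)-1-[(1R,2R)-1,2-dimethyl-2-(4-methylpent-3-enoyl)cyclopentyl]-4-methyloct-4-en-7-yn-2-one | CC(C)=CCC(=O)[C@]1(C)CCC[C@]1(C)CC(=O)C/C(C)=C/CC#C | intermediate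
20 | (E)-1-bromoprop-1-ene | C/C=C/Br | starting material
21 | hexacarbonylchromium, Cr(CO)6 | O=C=[Cr](=C=O)(=C=O)(=C=O)(=C=O)=C=O | starting material
22 | (E)-prop-1-en-1-yllithium | C/C=C/[Li] | intermediate
23 | lithium pentacarbonyl[(2E)-1-oxidobut-2-en-1-ylidene]chromate (acylchromate) | [Li+].C/C=C/C([O-])=[Cr](=C=O)(=C=O)(=C=O)(=C=O)=C=O | intermediate
24 | pentacarbonyl[(2E)-1-methoxybut-2-en-1-ylidene]chromium | COC(/C=C/C)=[Cr](=C=O)(=C=O)(=C=O)(=C=O)=C=O | intermediate
25 | 2-{(2E)-6-[(1R,2R)-1,2-dimethyl-2-(4-methylpent-3-enoyl)cyclopentyl]-3-methyl-5-oxohex-2-en-1-yl}-4-methoxy-6-methylphenol (present largely as its Cr(CO)3 complex; metal-free phenol drawn) | CC(C)=CCC(=O)[C@]1(C)CCC[C@]1(C)CC(=O)C/C(C)=C/Cc1cc(OC)cc(C)c1O | intermediate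
26 | 2-{(2E)-6-[(1R,2R)-1,2-dimethyl-2-(4-methylpent-3-enoyl)cyclopentyl]-3-methyl-5-oxohex-2-en-1-yl}-6-methylcyclohexa-2,5-diene-1,4-dione | CC(C)=CCC(=O)[C@]1(C)CCC[C@]1(C)CC(=O)C/C(C)=C/CC1=CC(=O)C=C(C)C1=O | target

Total step count: 14. Longest linear sequence: 11 steps (steps 1–7, 10–12 and 14); steps 8–9 and step 13 prepare the two side fragments.

Steps most likely to fail

Step 14. The chromium vinylcarbene formed after alkyne insertion may be diverted before CO insertion and ring closure (a second alkyne insertion, cyclisation without CO, or interception by the ketone and alkene functions), and the cerium work-up may over-oxidise the alkene and ketone array. The fallback keeps the same annulation but runs it on the small alkyne and carries the arene as its dimethyl ether. It sets out from 15: K2CO3 in MeOH gives {[(2E)-2-methylhex-2-en-5-yn-1-yl]sulfonyl}benzene F1. Heating F1 with 24 in THF at 50 °C and stirring in air (no cerium) gives 4-methoxy-2-methyl-6-[(2E)-3-methyl-4-(phenylsulfonyl)but-2-en-1-yl]phenol F2. MeI and K2CO3 in acetone give 2,5-dimethoxy-1-methyl-3-[(2E)-3-methyl-4-(phenylsulfonyl)but-2-en-1-yl]benzene F3. Lithiation with n-BuLi and acylation by lactone 10, as in step 10, give (4E)-6-(2,5-dimethoxy-3-methylphenyl)-1-[(1R,2R)-2-(1-hydroxy-4-methylpent-3-en-1-yl)-1,2-dimethylcyclopentyl]-4-methyl-3-(phenylsulfonyl)hex-4-en-2-one F4. Dess–Martin oxidation gives (4E)-6-(2,5-dimethoxy-3-methylphenyl)-1-[(1R,2R)-1,2-dimethyl-2-(4-methylpent-3-enoyl)cyclopentyl]-4-methyl-3-(phenylsulfonyl)hex-4-en-2-one F5, and SmI2 in THF/MeOH at −78 °C gives (4E)-6-(2,5-dimethoxy-3-methylphenyl)-1-[(1R,2R)-1,2-dimethyl-2-(4-methylpent-3-enoyl)cyclopentyl]-4-methylhex-4-en-2-one F6. Oxidative demethylation with (NH4)2Ce(NO3)6 in MeCN/H2O at 0 °C comes back to the route at 26.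

Step 5. Methyl transfer to the β-carbon, which is flanked by a quaternary centre, may be too slow, so that reagent decomposition, 1,2-addition or γ-deprotonation of the enone competes. The fallback replaces nucleophilic attack by an electrophilic cyclopropanation followed by reductive ring opening. It sets out from 6: NaBH4 with CeCl3·7H2O in MeOH (Luche reduction) gives (2RS,6aR)-6a-methyl-1,2,4,5,6,6a-hexahydropentalen-2-ol F7. Et2Zn and CH2I2 (hydroxyl-directed Simmons–Smith reaction; only the cis-fused tricycle can form, so the methylene enters on the face of the angular methyl) give (6R)-6-methyltricyclo[4.3.0.0(1,3)]nonan-4-ol F8. Dess–Martin oxidation gives (6R)-6-methyltricyclo[4.3.0.0(1,3)]nonan-4-one F9. Li in NH3/THF at −78 °C cleaves the exocyclic cyclopropane bond, the one aligned with the carbonyl π system, which unveils the angular methyl and the regiodefined lithium (3aS,6aR)-3a,6a-dimethyl-1,3a,4,5,6,6a-hexahydropentalen-2-olate F10. After removal of ammonia, TMSCl and Et3N in THF come back to the route at 7.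

Step 7. The prenyl reagent may partly attack through its substituted terminus (reverse-prenyl carbinol), or addition to the neopentyl aldehyde held as a carboxylate may stay incomplete. The fallback separates C–C bond formation from installation of the trisubstituted alkene. It sets out from 8: allylmagnesium bromide (2.5 equiv, THF, −78 to 0 °C), which has no regiochemical ambiguity, gives 2-[(1R,2R)-2-(1-hydroxybut-3-en-1-yl)-1,2-dimethylcyclopentyl]acetic acid F11. Acidification closes F11 to (4aR,7aR)-1-allyl-4a,7a-dimethylhexahydrocyclopenta[c]pyran-3(1H)-one F12. Cross-metathesis with excess 2-methylbut-2-ene and second-generation Grubbs catalyst, RuCl2(=CHPh)(H2IMes)(PCy3), in CH2Cl2 at 40 °C converts allyl into prenyl and comes back to the route at 10.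

Further compounds
F1 | step 14 | {[(2E)-2-methylhex-2-en-5-yn-1-yl]sulfonyl}benzene | O=S(=O)(C/C(C)=C/CC#C)c1ccccc1
F2 | step 14 | 4-methoxy-2-methyl-6-[(2E)-3-methyl-4-(phenylsulfonyl)but-2-en-1-yl]phenol | O=S(=O)(C/C(C)=C/Cc1cc(OC)cc(C)c1O)c1ccccc1
F3 | step 14 | 2,5-dimethoxy-1-methyl-3-[(2E)-3-methyl-4-(phenylsulfonyl)but-2-en-1-yl]benzene | O=S(=O)(C/C(C)=C/Cc1cc(OC)cc(C)c1OC)c1ccccc1
F4 | step 14 | (4E)-6-(2,5-dimethoxy-3-methylphenyl)-1-[(1R,2R)-2-(1-hydroxy-4-methylpent-3-en-1-yl)-1,2-dimethylcyclopentyl]-4-methyl-3-(phenylsulfonyl)hex-4-en-2-one | CC(C)=CCC(O)[C@]1(C)CCC[C@]1(C)CC(=O)C(S(=O)(=O)c1ccccc1)/C(C)=C/Cc1cc(OC)cc(C)c1OC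
F5 | step 14 | (4E)-6-(2,5-dimethoxy-3-methylphenyl)-1-[(1R,2R)-1,2-dimethyl-2-(4-methylpent-3-enoyl)cyclopentyl]-4-methyl-3-(phenylsulfonyl)hex-4-en-2-one | CC(C)=CCC(=O)[C@]1(C)CCC[C@]1(C)CC(=O)C(S(=O)(=O)c1ccccc1)/C(C)=C/Cc1cc(OC)cc(C)c1OC
F6 | step 14 | (4E)-6-(2,5-dimethoxy-3-methylphenyl)-1-[(1R,2R)-1,2-dimethyl-2-(4-methylpent-3-enoyl)cyclopentyl]-4-methylhex-4-en-2-one | CC(C)=CCC(=O)[C@]1(C)CCC[C@]1(C)CC(=O)C/C(C)=C/Cc1cc(OC)cc(C)c1OC
F7 | step 5 | (2RS,6aR)-6a-methyl-1,2,4,5,6,6a-hexahydropentalen-2-ol | OC1C=C2CCC[C@]2(C)C1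
F8 | step 5 | (6R)-6-methyltricyclo[4.3.0.0(1,3)]nonan-4-ol (cyclopropane methylene cis to the methyl) | OC1C[C@@]2(C)CCC[C@]23CC13
F9 | step 5 | (6R)-6-methyltricyclo[4.3.0.0(1,3)]nonan-4-one (cyclopropane methylene cis to the methyl) | O=C1C[C@@]2(C)CCC[C@]23CC13
F10 | step 5 | lithium (3aS,6aR)-3a,6a-dimethyl-1,3a,4,5,6,6a-hexahydropentalen-2-olate | [Li+].[O-]C1=C[C@]2(C)CCC[C@]2(C)C1
F11 | step 7 | 2-[(1R,2R)-2-(1-hydroxybut-3-en-1-yl)-1,2-dimethylcyclopentyl]acetic acid | C=CCC(O)[C@]1(C)CCC[C@]1(C)CC(=O)O
F12 | step 7 | (4aR,7aR)-1-allyl-4a,7a-dimethylhexahydrocyclopenta[c]pyran-3(1H)-one | C=CCC1OC(=O)C[C@@]2(C)CCC[C@@]12C
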